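**Retrosynthetic overview**
1. End-game: the γ-lactone comes from cis-dihydroxylation of a Δ8 alkene plus oxidation of the two isopropenyl-derived side chains; the oxirane from a 1-silyloxy-2-tosylate; the ester by acylation of the 6β-alcohol.
2. The C10 quaternary centre and C1 come from an Ireland–Claisen [3,3] rearrangement of an 8α-glycolate across Δ9(10), which leaves the Δ8 alkene.
3. The C5–C4 bond comes from a Claisen [3,3] rearrangement of a 9β-allenyl ether across Δ5(10), which delivers the 1-formylvinyl group directly.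
4. The 6,8,9-trioxygenated core comes from singlet-oxygen [4+2] addition to the Shapiro diene of (R)-carvone, then Mitsunobu inversion (C6), Rubottom oxidation (C8) and Luche reduction (C9).
5. Ring order: the cyclohexane is bought with (R)-carvone, whose stereocentre (C7) relays all the others; the oxirane closes in step 16; the γ-lactone forms in steps 19–20.

**Convention (assumption).** Locants are the elemane locants of the target: ring C5 (CH bearing C4(=C3H2)–C15HO), C6 (CH–O ester), C7 (CH bearing C11(=C13H2)–C12), C8 (lactone C–O), C9 (CHOH), C10 (quaternary; methyl C14; oxirane C1/C2). β is the ring face carrying the C10 methyl group, α the other face. The target read from the SMILES is 5β-side chain, 6β-O, 7β-side chain, 8α-O, 9α-OH, 10β-methyl, (1R)-oxirane. In (R)-carvone the carbonyl carbon is C5. All reagents are commercial and achiral.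

**Step 1**
Reactants: 1 (R)-(−)-carvone
Product: 2 (R)-carvone p-toluenesulfonylhydrazone
Conditions: TsNHNH2, EtOH, AcOH (cat.), 25 °C
Reagents that add atoms: p-toluenesulfonohydrazide NNS(=O)(=O)c1ccc(C)cc1
Why: Acid-catalysed hydrazone condensation at the enone carbonyl; the carvone stereocentre (future C7) is untouched.

**Step 2**
Reactants: 2 (R)-carvone p-toluenesulfonylhydrazone
Product: 3 (5R)-2-methyl-5-(prop-1-en-2-yl)cyclohexa-1,3-diene
Conditions: MeLi (2.2 equiv), Et2O, 0 → 25 °C; then H2O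
Reagents that add atoms: none
Why: Shapiro reaction: the hydrazone dianion loses sulfinate and N2 after α'-deprotonation and the vinyllithium is protonated to the homoannular diene (C5=C6, C9=C10), with C7 untouched.

**Step 3**
Reactants: 3 (5R)-2-methyl-5-(prop-1-en-2-yl)cyclohexa-1,3-diene
Product: 5 (4R,5S)-4-hydroxy-2-methyl-5-(prop-1-en-2-yl)cyclohex-2-en-1-one (6α-hydroxy-9-ketone), via endoperoxide 4 (not isolated)
Conditions: O2, tetraphenylporphyrin (cat.), hν (visible), CH2Cl2, −78 °C; then Et3N (0.5 equiv), 0 °C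
Reagents that add atoms: dioxygen O=O
Why: [4+2] cycloaddition of singlet oxygen on the diene face anti to the isopropenyl group sets the 6α-oxygen, and Kornblum–DeLaMare fragmentation by loss of the less hindered bridgehead proton (H9) gives the γ-hydroxy enone.

**Step 4**
Reactants: 5 (4R,5S)-4-hydroxy-2-methyl-5-(prop-1-en-2-yl)cyclohex-2-en-1-one
Product: 6 (1S,6S)-3-methyl-4-oxo-6-(prop-1-en-2-yl)cyclohex-2-en-1-yl benzoate (6β-benzoate)
Conditions: PhCO2H, PPh3, DIAD, THF, 0 → 25 °C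
Reagents that add atoms: benzoic acid OC(=O)c1ccccc1
Why: Mitsunobu esterification proceeds by SN2 inversion at the allylic carbinol and gives the 6β-oxygen (cis to isopropenyl) that the target needs.

**Step 5**
Reactants: 6 (1S,6S)-3-methyl-4-oxo-6-(prop-1-en-2-yl)cyclohex-2-en-1-yl benzoate
Product: 8 3-methyl-4-oxo-6-(prop-1-en-2-yl)-5-(triisopropylsilyloxy)cyclohex-2-en-1-yl benzoate (6β-OBz; 7β-isopropenyl; 8α-OTIPS; 9-ketone), via TIPS dienol ether 7 (not isolated)
Conditions: LiN(SiMe3)2, THF, −78 °C; iPr3SiOTf; then mCPBA, CH2Cl2, −20 °C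
Reagents that add atoms: triisopropylsilyl trifluoromethanesulfonate CC(C)[Si](OS(=O)(=O)C(F)(F)F)(C(C)C)C(C)C; 3-chloroperoxybenzoic acid OOC(=O)c1cccc(Cl)c1
Why: Rubottom oxidation: the kinetic cross-conjugated silyl dienol ether is epoxidised anti to the isopropenyl and benzoate groups and a 1,4-silyl shift gives the 8α-silyloxy ketone.

**Step 6**
Reactants: 8 6β-benzoyloxy-8α-(triisopropylsilyloxy) enone
Product: 9 4-hydroxy-3-methyl-6-(prop-1-en-2-yl)-5-(triisopropylsilyloxy)cyclohex-2-en-1-yl benzoate (9β-OH cis to isopropenyl and trans to 8α-OTIPS)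
Conditions: NaBH4, CeCl3·7H2O, MeOH, −78 → 0 °C
Reagents that add atoms: none
Why: Luche 1,2-reduction with axial hydride delivery gives the equatorial 9β-alcohol.

**Step 7**
Reactants: 9 9β-allylic alcohol
Product: 10 3-methyl-6-(prop-1-en-2-yl)-4-(prop-2-yn-1-yloxy)-5-(triisopropylsilyloxy)cyclohex-2-en-1-yl benzoate (9β-propargyl ether)
Conditions: NaH, THF/DMF, 0 °C; HC≡CCH2Br, Bu4NI (cat.), 0 → 25 °C
Reagents that add atoms: propargyl bromide BrCC#C
Why: Williamson etherification of the sodium alkoxide; the bulky TIPS ether resists 1,2-silyl migration and no stereocentre is involved.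

**Step 8**
Reactants: 10 9β-propargyl ether
Product: 13 2-(3-hydroxyprop-1-en-2-yl)-3-methyl-6-(prop-1-en-2-yl)-5-(triisopropylsilyloxy)cyclohex-3-en-1-yl benzoate (5β-side chain; 6β-OBz; 7β-isopropenyl; 8α-OTIPS; Δ9(10)), via allenyl ether 11 (not isolated), via enal 12 (not isolated)
Conditions: KOtBu (0.3 equiv), THF, 0 °C; filtration through neutral Al2O3; PhMe, 110 °C; then NaBH4, CeCl3·7H2O, MeOH, −20 °C
Reagents that add atoms: none
Why: Propargyl-to-allenyl isomerisation, then allenyl ether Claisen rearrangement ([3,3]-sigmatropic) forms C5–C4 suprafacially from the 9β-oxygen so the 1-formylvinyl group arrives 5β; Luche reduction stores the base-sensitive enal as the allylic alcohol.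

**Step 9**
Reactants: 13 5β-(3-hydroxyprop-1-en-2-yl) silyl ether
Product: 14 5-hydroxy-2-(3-hydroxyprop-1-en-2-yl)-3-methyl-6-(prop-1-en-2-yl)cyclohex-3-en-1-yl benzoate (8α,15-diol)
Conditions: Bu4NF, AcOH (1:1), THF, 25 °C
Reagents that add atoms: none
Why: Buffered fluoride desilylation frees the 8α-allylic alcohol while the benzoate survives.

**Step 10**
Reactants: 14 8α,15-diol
Product: 15 2-[3-(tert-butyldimethylsilyloxy)prop-1-en-2-yl]-5-hydroxy-3-methyl-6-(prop-1-en-2-yl)cyclohex-3-en-1-yl benzoate (15-OTBS; free 8α-OH)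
Conditions: t-BuMe2SiCl, imidazole, CH2Cl2, 0 °C
Reagents that add atoms: tert-butyldimethylsilyl chloride CC(C)(C)[Si](C)(C)Cl
Why: The unhindered primary allylic alcohol is silylated selectively over the hindered secondary 8α-alcohol.

**Step 11**
Reactants: 15 15-O-TBS 8α-alcohol
Product: 16 8α-O-[(tert-butyldimethylsilyloxy)acetyl] ester of 15
Conditions: t-BuMe2SiOCH2CO2H, DCC, DMAP (cat.), CH2Cl2, 0 → 25 °C
Reagents that add atoms: 2-[(tert-butyldimethylsilyl)oxy]acetic acid CC(C)(C)[Si](C)(C)OCC(=O)O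
Why: Steglich esterification acylates the only free hydroxyl.

**Step 12**
Reactants: 16 8α-glycolate ester
Product: 19 (2R)-2-(tert-butyldimethylsilyloxy)-2-[5-benzoyloxy-6-[3-(tert-butyldimethylsilyloxy)prop-1-en-2-yl]-1-methyl-4-(prop-1-en-2-yl)cyclohex-2-en-1-yl]acetic acid (10β-methyl; 10α-C1; Δ8), via silyl ketene acetal 17 (not isolated), via trimethylsilyl ester 18 (not isolated)
Conditions: LiN(SiMe3)2, Me3SiCl, Et3N, THF, −78 → 25 °C; then PhMe, 90 °C; aq. citric acid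
Reagents that add atoms: none
Why: Ireland–Claisen rearrangement ([3,3]-sigmatropic) forms the C10–C1 bond suprafacially on the α-face, giving the 10β-methyl quaternary centre and the Δ8 alkene; the boat-like transition state expected for the Z ketene acetal of a cyclohexenyl ester gives (1R).

**Step 13**
Reactants: 19 silyloxy acid
Product: 20 (2R)-2-(tert-butyldimethylsilyloxy)-2-[ring]ethanol with free 6β-OH (C2 and C6 diol; 15-OTBS)
Conditions: LiAlH4, THF, 0 → 25 °C; then Na2SO4·10H2O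
Reagents that add atoms: none
Why: Hydride reduction takes the acid to the primary alcohol and cleaves the benzoate, leaving silyl ethers and alkenes untouched.

**Step 14**
Reactants: 20 diol
Product: 21 C2 p-toluenesulfonate of 20 (6β-OH free)
Conditions: TsCl, pyridine, DMAP (cat.), CH2Cl2, 0 °C
Reagents that add atoms: p-toluenesulfonyl chloride Cc1ccc(cc1)S(=O)(=O)Cl
Why: Sulfonylation selects the primary alcohol over the hindered axial 6β-alcohol.

**Step 15**
Reactants: 21 tosylate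
Product: 22 6β-methacrylate of 21
Conditions: methacrylic anhydride, DMAP, Et3N, BHT (cat.), CH2Cl2, 40 °C
Reagents that add atoms: methacrylic anhydride CC(=C)C(=O)OC(=O)C(C)=C
Why: DMAP-catalysed acylation of the remaining 6β-hydroxyl installs the ester with retention.

**Step 16**
Reactants: 22 methacrylate tosylate
Product: 23 6β-methacrylate carrying the (1R)-oxirane on C10 and the free 15-alcohol
Conditions: Bu4NF (3 equiv), THF, 0 → 25 °C
Reagents that add atoms: none
Why: Fluoride cleaves both silyl ethers and the C1 alkoxide displaces the neighbouring primary tosylate (intramolecular Williamson, 3-exo-tet), closing the oxirane with retention at C1.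

**Step 17**
Reactants: 23 epoxy alcohol
Product: 24 12,15-diol (7β-(3-hydroxyprop-1-en-2-yl) group)
Conditions: SeO2 (0.5 equiv), t-BuOOH, CH2Cl2, 25 °C
Reagents that add atoms: selenium dioxide O=[Se]=O (oxygen donor, re-formed by tert-butyl hydroperoxide CC(C)(C)OO)
Why: SeO2 allylic oxidation (ene reaction then [2,3]-sigmatropic shift) hydroxylates the methyl group of the only electron-rich 1,1-disubstituted alkene; conjugated and hindered alkenes react far more slowly.

**Step 18**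
Reactants: 24 12,15-diol
Product: 25 12,15-dialdehyde (two 1-formylvinyl groups)
Conditions: MnO2, CH2Cl2, 25 °C
Reagents that add atoms: none
Why: MnO2 oxidises only allylic alcohols, so both primary allylic alcohols (including any 15-alcohol already oxidised in step 17) converge on the dialdehyde.

**Step 19**
Reactants: 25 12,15-dialdehyde
Product: 27 8α,12-lactol with free 9α-OH (anomeric mixture), via diol dialdehyde 26 (not isolated)
Conditions: OsO4 (2 mol %), N-methylmorpholine N-oxide, acetone/H2O, 0 °C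
Reagents that add atoms: osmium tetroxide O=[Os](=O)(=O)=O; N-methylmorpholine N-oxide C[N+]1([O-])CCOCC1; water O
Why: Upjohn dihydroxylation: electrophilic OsO4 takes the only non-conjugated alkene (Δ8) from the α-face, anti to the pseudo-axial 10β-methyl and 6β-ester, and the 8α-hydroxyl closes onto the C12 aldehyde as the trans-fused lactol.

**Step 20**
Reactants: 27 lactol
Product: 28 target CNP0228781.2
Conditions: MnO2, CH2Cl2, 25 °C
Reagents that add atoms: none
Why: MnO2 oxidises the allylic hemiacetal to the α-methylene-γ-lactone; the hindered non-allylic 9α-alcohol and the enal are inert.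

**Compound list**
1 | (R)-(−)-carvone, (5R)-2-methyl-5-(prop-1-en-2-yl)cyclohex-2-en-1-one | C1[C@H](C(C)=C)CC=C(C)C1=O | starting material
2 | (R)-carvone p-toluenesulfonylhydrazone | C1[C@H](C(C)=C)CC=C(C)C1=NNS(=O)(=O)c2ccc(C)cc2 | intermediate
3 | (5R)-2-methyl-5-(prop-1-en-2-yl)cyclohexa-1,3-diene | C1=CC(C)=CC[C@H]1C(C)=C | intermediate
4 | endoperoxide: 5-methyl-8-(prop-1-en-2-yl)-2,3-dioxabicyclo[2.2.2]oct-5-ene, O–O bridge anti to isopropenyl | [C@@H]12[C@H](C(C)=C)C[C@@H](OO1)C(C)=C2 | intermediate (not isolated)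
5 | (4R,5S)-4-hydroxy-2-methyl-5-(prop-1-en-2-yl)cyclohex-2-en-1-one (OH trans to isopropenyl; 6α-OH, 9-ketone) | O[C@H]1[C@H](C(C)=C)CC(=O)C(C)=C1 | intermediate
6 | (1S,6S)-3-methyl-4-oxo-6-(prop-1-en-2-yl)cyclohex-2-en-1-yl benzoate (6β-benzoate, cis to isopropenyl) | O=C(c2ccccc2)O[C@@H]1[C@H](C(C)=C)CC(=O)C(C)=C1 | intermediate
7 | cross-conjugated triisopropylsilyl dienol ether of 6 (C8=C9–OTIPS) | O=C(c2ccccc2)O[C@@H]1[C@H](C(C)=C)C=C(O[Si](C(C)C)(C(C)C)C(C)C)C(C)=C1 | intermediate (not isolated)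
8 | 3-methyl-4-oxo-6-(prop-1-en-2-yl)-5-(triisopropylsilyloxy)cyclohex-2-en-1-yl benzoate (6β-OBz, 7β-isopropenyl, 8α-OTIPS) | O=C(c2ccccc2)O[C@@H]1[C@H](C(C)=C)[C@@H](O[Si](C(C)C)(C(C)C)C(C)C)C(=O)C(C)=C1 | intermediate
9 | 4-hydroxy-3-methyl-6-(prop-1-en-2-yl)-5-(triisopropylsilyloxy)cyclohex-2-en-1-yl benzoate (9β-OH) | O=C(c2ccccc2)O[C@@H]1[C@H](C(C)=C)[C@@H](O[Si](C(C)C)(C(C)C)C(C)C)[C@H](O)C(C)=C1 | intermediate
10 | 9β-propargyl ether of 9 | O=C(c2ccccc2)O[C@@H]1[C@H](C(C)=C)[C@@H](O[Si](C(C)C)(C(C)C)C(C)C)[C@H](OCC#C)C(C)=C1 | intermediate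
11 | 9β-allenyl (propa-1,2-dienyl) ether | O=C(c2ccccc2)O[C@@H]1[C@H](C(C)=C)[C@@H](O[Si](C(C)C)(C(C)C)C(C)C)[C@H](OC=C=C)C(C)=C1 | intermediate (not isolated)
12 | enal: 3-methyl-2-(3-oxoprop-1-en-2-yl)-6-(prop-1-en-2-yl)-5-(triisopropylsilyloxy)cyclohex-3-en-1-yl benzoate (5β-formylvinyl, Δ9(10)) | O=C(c2ccccc2)O[C@@H]1[C@H](C(C)=C)[C@@H](O[Si](C(C)C)(C(C)C)C(C)C)C=C(C)[C@@H]1C(=C)C=O | intermediate (not isolated)
13 | 2-(3-hydroxyprop-1-en-2-yl)-3-methyl-6-(prop-1-en-2-yl)-5-(triisopropylsilyloxy)cyclohex-3-en-1-yl benzoate | O=C(c2ccccc2)O[C@@H]1[C@H](C(C)=C)[C@@H](O[Si](C(C)C)(C(C)C)C(C)C)C=C(C)[C@@H]1C(=C)CO | intermediate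
14 | 5-hydroxy-2-(3-hydroxyprop-1-en-2-yl)-3-methyl-6-(prop-1-en-2-yl)cyclohex-3-en-1-yl benzoate (8α,15-diol) | O=C(c2ccccc2)O[C@@H]1[C@H](C(C)=C)[C@@H](O)C=C(C)[C@@H]1C(=C)CO | intermediate
15 | 15-O-TBS ether of 14 (free 8α-OH) | O=C(c2ccccc2)O[C@@H]1[C@H](C(C)=C)[C@@H](O)C=C(C)[C@@H]1C(=C)CO[Si](C)(C)C(C)(C)C | intermediate
16 | 8α-O-[(tert-butyldimethylsilyloxy)acetyl] ester of 15 | O=C(c2ccccc2)O[C@@H]1[C@H](C(C)=C)[C@@H](OC(=O)CO[Si](C)(C)C(C)(C)C)C=C(C)[C@@H]1C(=C)CO[Si](C)(C)C(C)(C)C | intermediate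
17 | (Z)-O-trimethylsilyl ketene acetal of 16 | O=C(c2ccccc2)O[C@@H]1[C@H](C(C)=C)[C@@H](O/C(O[Si](C)(C)C)=C/O[Si](C)(C)C(C)(C)C)C=C(C)[C@@H]1C(=C)CO[Si](C)(C)C(C)(C)C | intermediate (not isolated)
18 | trimethylsilyl ester of 19 | O=C(c2ccccc2)O[C@@H]1[C@H](C(C)=C)C=C[C@@](C)([C@@H](O[Si](C)(C)C(C)(C)C)C(=O)O[Si](C)(C)C)[C@@H]1C(=C)CO[Si](C)(C)C(C)(C)C | intermediate (not isolated)
19 | (2R)-2-(tert-butyldimethylsilyloxy)-2-[5-benzoyloxy-6-[3-(tert-butyldimethylsilyloxy)prop-1-en-2-yl]-1-methyl-4-(prop-1-en-2-yl)cyclohex-2-en-1-yl]acetic acid (10β-Me, 10α-C1, Δ8) | O=C(c2ccccc2)O[C@@H]1[C@H](C(C)=C)C=C[C@@](C)([C@@H](O[Si](C)(C)C(C)(C)C)C(=O)O)[C@@H]1C(=C)CO[Si](C)(C)C(C)(C)C | intermediate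
20 | diol: C2 primary alcohol and 6β-OH; (1R)-OTBS; 15-OTBS | O[C@@H]1[C@H](C(C)=C)C=C[C@@](C)([C@@H](O[Si](C)(C)C(C)(C)C)CO)[C@@H]1C(=C)CO[Si](C)(C)C(C)(C)C | intermediate
21 | C2 p-toluenesulfonate of 20 | O[C@@H]1[C@H](C(C)=C)C=C[C@@](C)([C@@H](O[Si](C)(C)C(C)(C)C)COS(=O)(=O)c2ccc(C)cc2)[C@@H]1C(=C)CO[Si](C)(C)C(C)(C)C | intermediate
22 | 6β-methacrylate of 21 | C=C(C)C(=O)O[C@@H]1[C@H](C(C)=C)C=C[C@@](C)([C@@H](O[Si](C)(C)C(C)(C)C)COS(=O)(=O)c2ccc(C)cc2)[C@@H]1C(=C)CO[Si](C)(C)C(C)(C)C | intermediate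
23 | 6β-methacrylate with (1R)-oxirane on C10, 5β-(3-hydroxyprop-1-en-2-yl), 7β-isopropenyl, Δ8 | C=C(C)C(=O)O[C@@H]1[C@H](C(C)=C)C=C[C@@](C)([C@@H]2CO2)[C@@H]1C(=C)CO | intermediate
24 | 12,15-diol (both side chains 3-hydroxyprop-1-en-2-yl) | C=C(C)C(=O)O[C@@H]1[C@H](C(CO)=C)C=C[C@@](C)([C@@H]2CO2)[C@@H]1C(=C)CO | intermediate
25 | 12,15-dialdehyde (both side chains 1-formylvinyl) | C=C(C)C(=O)O[C@@H]1[C@H](C(C=O)=C)C=C[C@@](C)([C@@H]2CO2)[C@@H]1C(=C)C=O | intermediate
26 | 8α,9α-diol dialdehyde | C=C(C)C(=O)O[C@@H]1[C@H](C(C=O)=C)[C@@H](O)[C@@H](O)[C@@](C)([C@@H]2CO2)[C@@H]1C(=C)C=O | intermediate (not isolated)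
27 | 8α,12-lactol (anomers) with free 9α-OH | C=C(C)C(=O)O[C@@H]1[C@@H]2C(=C)C(O)O[C@H]2[C@@H](O)[C@@](C)([C@@H]2CO2)[C@@H]1C(=C)C=O | intermediate
28 | CNP0228781.2 | C=C(C)C(=O)O[C@@H]1[C@@H]2C(=C)C(=O)O[C@H]2[C@@H](O)[C@@](C)([C@@H]2CO2)[C@@H]1C(=C)C=O | target

**Totals.** 20 steps, all in one line; longest linear sequence 20 steps from (R)-carvone.

**Steps most likely to fail**

Step 3. The singlet-oxygen addition is only moderately face-selective (the syn adduct is removed at 5), and the base fragmentation could also abstract H6 and give the regioisomeric ketone. Fallback: setting out from 3, the endoperoxide 4 is reduced instead (Zn, AcOH, CH2Cl2) to the cis-diol 2-methyl-5-(prop-1-en-2-yl)cyclohex-2-ene-1,4-diol F1. The less hindered allylic carbinol (C9, flanked by CH2) is then oxidised chemoselectively (MnO2, CH2Cl2), which comes back to the route at 5.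

Step 12. The rearrangement must build a quaternary centre through a ring conformer with syn-axial C5 and C7 substituents, and the C1 configuration rests on the boat-versus-chair preference. Fallback: setting out from 15, O-alkylation (NaH, BrCH2CO2H, THF/DMF) gives the 8α-(carboxymethyl) ether F2. Its dianion (LiN(iPr)2, THF, −78 → 0 °C) undergoes a [2,3]-Wittig rearrangement, again suprafacial from the 8α-oxygen, to the α-hydroxy acid F3, with the C1 epimers separated at this point. Silylation (t-BuMe2SiOTf, 2,6-lutidine) gives the bis-silyl derivative F4, and hydrolysis of its silyl ester with aqueous AcOH comes back to the route at 19.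

Step 19. The hindered Δ8 alkene must be osmylated faster than the methacrylate and the two enal alkenes. Fallback: setting out from 21, acylation with 2-bromo-2-methylpropanoyl bromide (pyridine, CH2Cl2) gives the saturated bromoisobutyrate F5. It is carried through the same operations: Bu4NF to the epoxy alcohol F6, SeO2/t-BuOOH to the diol F7, MnO2 to the dialdehyde F8, OsO4/N-methylmorpholine N-oxide to the lactol F9, and MnO2 to the bromo lactone F10. A last E2 elimination of HBr (DBU, CH2Cl2, 0 °C) unveils the methacrylate and comes back to the route at 28.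

**Further compounds**
F1 | step 3 | 2-methyl-5-(prop-1-en-2-yl)cyclohex-2-ene-1,4-diol, both hydroxyls trans to isopropenyl (6α,9α-diol) | O[C@H]1[C@H](C(C)=C)C[C@@H](O)C(C)=C1
F2 | step 12 | 8α-(carboxymethoxy) ether of 15 | O=C(c2ccccc2)O[C@@H]1[C@H](C(C)=C)[C@@H](OCC(=O)O)C=C(C)[C@@H]1C(=C)CO[Si](C)(C)C(C)(C)C
F3 | step 12 | (2R)-2-hydroxy acid corresponding to 19 (free C1 hydroxyl) | O=C(c2ccccc2)O[C@@H]1[C@H](C(C)=C)C=C[C@@](C)([C@@H](O)C(=O)O)[C@@H]1C(=C)CO[Si](C)(C)C(C)(C)C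
F4 | step 12 | tert-butyldimethylsilyl ester of 19 | O=C(c2ccccc2)O[C@@H]1[C@H](C(C)=C)C=C[C@@](C)([C@@H](O[Si](C)(C)C(C)(C)C)C(=O)O[Si](C)(C)C(C)(C)C)[C@@H]1C(=C)CO[Si](C)(C)C(C)(C)C
F5 | step 19 | 6β-(2-bromo-2-methylpropanoate) of 21 | CC(C)(Br)C(=O)O[C@@H]1[C@H](C(C)=C)C=C[C@@](C)([C@@H](O[Si](C)(C)C(C)(C)C)COS(=O)(=O)c2ccc(C)cc2)[C@@H]1C(=C)CO[Si](C)(C)C(C)(C)C
F6 | step 19 | bromoisobutyrate analogue of 23 | CC(C)(Br)C(=O)O[C@@H]1[C@H](C(C)=C)C=C[C@@](C)([C@@H]2CO2)[C@@H]1C(=C)CO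
F7 | step 19 | bromoisobutyrate analogue of 24 | CC(C)(Br)C(=O)O[C@@H]1[C@H](C(CO)=C)C=C[C@@](C)([C@@H]2CO2)[C@@H]1C(=C)CO
F8 | step 19 | bromoisobutyrate analogue of 25 | CC(C)(Br)C(=O)O[C@@H]1[C@H](C(C=O)=C)C=C[C@@](C)([C@@H]2CO2)[C@@H]1C(=C)C=O
F9 | step 19 | bromoisobutyrate analogue of 27 | CC(C)(Br)C(=O)O[C@@H]1[C@@H]2C(=C)C(O)O[C@H]2[C@@H](O)[C@@](C)([C@@H]2CO2)[C@@H]1C(=C)C=O
F10 | step 19 | 6β-(2-bromo-2-methylpropanoate) analogue of 28 | CC(C)(Br)C(=O)O[C@@H]1[C@@H]2C(=C)C(=O)O[C@H]2[C@@H](O)[C@@](C)([C@@H]2CO2)[C@@H]1C(=C)C=O
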